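## Structural features

Argophyllin A is a germacranolide: a ten-membered carbocycle (C1–C10) trans-fused along C6–C7 to an α-methylene-γ-butyrolactone (O–C6–C7–C11–C12, with the exocyclic C11=C13). The carbocycle carries seven stereocentres in two clusters. One cluster is the trisubstituted 1β,10α-epoxide (C14 methyl on C10) together with the trans-vicinal diol made of the secondary 3β-carbinol and the tertiary 4α-carbinol (C15 methyl on C4). The other is the contiguous triad C6 (lactone oxygen, α), C7 (C11, β) and C8 (angelate, β). The clusters are insulated from each other by the methylene groups C5 and C9, and C2 separates the epoxide from the diol, so stereochemical information passes between them only through the conformation of the medium ring. Fragile features are the exo-methylene lactone (Michael and hydrogen-atom acceptor), the (Z)-2-methylbut-2-enoate (isomerises to the tiglate), and the epoxide flanked by two hydroxyls (transannular ether formation under acid). Every precursor that still holds the (E,E)-1(10),4-diene is also open to Cope rearrangement and proton-induced transannular cyclisation. The real difficulty is the oxygen pattern: five C–O bonds must be placed on a flexible ring with no carbonyl group to direct them, and the lactone oxygen sits on C6, which in the trienoic acid is one allylic CH2 among six allylic positions (C2, C3, C6, C9, C14, C15). The key step exploits the fact that C6–Hα is both allylic to C4=C5 and γ to the C12 carboxyl group: a P450 pocket that binds the carboxylate and the 8β-hydroxyl oxidises exactly this bond, and the new 6α-hydroxyl then lies 1,4 to C12 and closes the lactone ring by itself.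

## Logic of the disconnections

21 ⇒ 19. The C11=C13 π bond is exchanged for a C13–N σ bond (forward through the quaternary salt 20). 21 unites a Michael acceptor, an acid-labile epoxide and a free diol, so the last forward operation should be the mildest one available. The gain is that no earlier intermediate has an exo-methylene group when it meets fluoride, amines or a metal hydride. Forward, alkylation must occur on nitrogen only and elimination must proceed at bicarbonate pH.

19 ⇒ 18. The O–Si bond at C3 is cut. The silyl group is needed because the C3 hydroxyl must be told apart from the C8 hydroxyl at the acylation stage. Forward, fluoride must remove it without touching the epoxide or the two esters, which is why the Michael acceptor is still masked at that point.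

18 ⇒ 15 + 16. The acyl–oxygen bond of the C8 ester is cut, which removes the only appendage and the Z-olefin. The ester is attached after the radical hydration because a conjugated trisubstituted ester olefin would not pass unchanged through hydrogen-atom-transfer conditions. The demand is acylation of a hindered secondary alcohol that leaves the tertiary C4 hydroxyl alone and does not isomerise the double bond of 16.

15 ⇒ 14. The C4–O bond and one C5–H bond are cut (retro-hydration). The C4 carbinol with its methyl group and the neighbouring CH2 is the Markovnikov water adduct of the trisubstituted C4=C5 olefin; the cut removes one stereocentre and restores the olefin of the biogenetic diene. Forward, hydrogen must go to C5 and oxygen to the α face of C4, and no other C=C may be present, so the epoxide must already be in place and the methylene lactone masked.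

14 ⇒ 13. The C13–N bond is cut. The amine is a traceless mask put on by conjugate addition; it costs one step in and one step out.

13 ⇒ 12. The two C–O bonds of the epoxide are cut back to the C1=C10 olefin. This is the more electron-rich ring olefin and the (E,E)-diene has a defined crown shape, so the forward epoxidation can be site- and face-selective. It must be buffered, because the epoxide and the C4=C5 olefin cyclise transannularly under acid.

12 ⇒ 11. The O–Si bond is cut. Forward, silylation has to choose the allylic C3 hydroxyl over the more hindered C8 hydroxyl.

11 ⇒ 10. The C3–O bond is cut to a C–H bond. No chemical oxidant is trusted here: ene-type reagents such as SeO2 go for the C15 (or C14) methyl of such ring olefins and invert the olefin geometry, and radical oxidants cannot be relied on to single out C3 while both ring olefins are present. A second P450, which hydroxylates C3 on the β face of close relatives of 10, is therefore chosen. The demand is that it tolerates the extra 8β-hydroxyl.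

10 ⇒ 8. This is the strategic cut: the C6–O and O–C12 bonds are broken, which opens the lactone ring, removes the C6 stereocentre and leads to the monocyclic acid of the sunflower pathway. Forward, one allylic CH2 among six allylic positions must be hydroxylated on the α face, which only an enzyme can do; closure of 9 is then spontaneous. 8 is left without any protecting group, because the free carboxylate and the free 8β-hydroxyl are the recognition elements of the enzyme.

8 ⇒ 3. The C8–O bond, the C–O bonds at C12 and the ring bond C6–C7 are cut (through 7, 6, 5 and 4). A chiral ten-membered ring with two stereocentres goes back to an achiral acyclic diphosphate. The carbon that loses its oxygen in the cyclisation is C6, the same carbon that the key step re-oxygenates. Forward, the cyclase must set C7 and both E olefins, and two P450 enzymes must oxidise C12 and C8 in their native order.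

3 ⇒ 2 ⇒ 1. The C–O–P bond and then the C–Br bond are cut, back to the commercial alcohol. The forward displacements must not scramble the 2E olefin.

## Other disconnections considered

Alternative 1: The cut runs through C5–C6 and C4–O. Forward, the aldoxime A1 is an open chain that already holds the epoxide, the C3 and C8 silyl ethers and an isopropenyl terminus (C4=C5). NaOCl would oxidise it to the nitrile oxide, which would add across C4=C5, close the ten-membered ring and give the bridged isoxazoline A2.
- In its favour: a concerted, stereospecific cycloaddition makes one C–C and one C–O bond. The oxygen lands on C4 by the normal regiochemistry of a 1,1-disubstituted olefin. Reductive N–O cleavage would unveil the C4 tertiary carbinol, the C5 methylene and a C6 ketone together.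
- Where it is equal or better: on the regiochemistry of the C4 oxygen it is better than the chosen plan, which relies on a radical hydration, and it needs no enzyme. In skeletal bonds made by the key step the two plans are equal (two each).
- Against it here: closure of a ten-membered carbocycle through a bridged transition state must overcome transannular strain and compete with furoxan dimerisation. The configuration of the new quaternary C4 depends on the folding of a flexible chain, and the epoxide must survive hypochlorite. After the key step the C6 ketone still has to be reduced to the 6α-alcohol, the lactone closed, C13 introduced by α-methylenation and the angelate attached.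
- Comparison: A1, with five stereocentres, is a long linear target in itself, so the step count would be expected to be roughly twice that of the chosen plan. The C6 and C11/C13 problems that the P450 step settles in one operation stay open.

Alternative 2: The cut is the C8–C9 bond, with the C6–C1 bond of a six-membered template re-formed in the retrosynthetic direction. Forward, the potassium alkoxide of the trans-1,2-divinylcyclohexanol A3 (KH, 18-crown-6) would rearrange by an anionic oxy-Cope process through a chair, open the cyclohexane and, after protonation of the C6 enolate, give the cyclodecenone A4.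
- In its favour: the chair transition state transfers the configuration of the template into the E geometry of C1=C10 and into the C8 stereocentre. The ring is made by expansion, not by an entropically costly cyclisation. The C3/C4 diol is set on a cyclohexane, where facial control is routine.
- Where it is equal or better: on the C3/C4 oxygens and on mechanistic predictability it is the better plan.
- Against it here: A4 has no C11–C13 unit and no C6 stereocentre. C7 must therefore be alkylated regioselectively next to a ketone that can also enolise towards C5, where the β-alkoxy group on C4 invites elimination; that risk already exists under the strongly basic conditions of the rearrangement. The silyl group on C8 needs an oxidative C–Si cleavage whose electrophilic activation is hard to reconcile with the trisubstituted olefin. The adjacency of the carbinol and isopropenyl carbons in A3 calls for a carbonyl transposition on the carvone ring.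
- Comparison: in step economy the chosen plan is clearly shorter. Structurally, A4 delivers the carbocycle and leaves the whole lactone to be built, whereas the chosen key step delivers the lactone and leaves the C1–C4 oxygens to be added.

Alternative 3: The cut trades the C1=C10 π bond and a C4 carbonyl for a C4–C10 σ bond in a cis-fused hydroazulene. Forward, KOtBu would deprotonate the tertiary C4 alcohol of the mesylate A5, the C4–C10 bond would break as the C1 mesylate leaves (Grob fragmentation), and the (E)-cyclodecenone A6 would result.
- In its favour: the fragmentation is stereospecific (anti-periplanar C4–C10 and C1–O bonds), so the E olefin follows from the relative configuration at C1 and C10. C3, C6, C7 and C8 are set on a rigid bicycle, and the olefin appears exactly where the epoxide is wanted.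
- Where it is equal or better: in control of the E geometry it is the equal of the cyclase in the chosen plan. At C3, which is made by synthesis and not by C–H oxidation, it is better.
- Against it here: A6 is a C4 ketone without C15. A methyl nucleophile would have to add with the right facial sense on a flexible ring, next to an enolisable α-silyloxy centre (C3) and a β-alkoxy group (C6) that can eliminate, also under KOtBu. A5 has seven stereocentres, one of them a quaternary carbon, and is a long synthesis. The C12 ether must later be oxidised to the acid and lactonised, followed by epoxidation and acylation.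
- Comparison: the chosen plan is far shorter. Mechanistically the alternative is more predictable at the ring-forming stage but postpones the C4 stereocentre to a less controlled addition; the chosen plan has the opposite profile (secure ring and lactone, riskier late oxygenations).

Key step: step 4

Assumption: germacrene A synthase, the four P450 enzymes with their reductase and glucose dehydrogenase are used as heterologously expressed catalysts (recombinant protein or yeast microsomes) and count as reagents, not starting materials; 14 is drawn as the expected 11βH epimer, a centre that is erased in step 12.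

Check of the structures: 8 and 10 as drawn carry 6α-O (in 10), the C7 side chain β and 8β-O, with both ring olefins E, which is what 21 requires; no structure had to be corrected.

## Route

Step 1
Reactants: 1 (2E,6E)-farnesol
Product: 2 (2E,6E)-farnesyl bromide
Conditions: PBr3 (0.4 equiv), Et2O, −10 to 0 °C
Reagents that add atoms: phosphorus tribromide, BrP(Br)Br
Why: Bromination of a primary allylic alcohol by SN2 displacement on its phosphite ester; the low temperature keeps the 2E geometry and avoids allylic transposition, and the crude bromide is used at once.

Step 2
Reactants: 2 (2E,6E)-farnesyl bromide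
Product: 3 (2E,6E)-farnesyl diphosphate
Conditions: (nBu4N)3HP2O7, MeCN, rt; NH4+ cation-exchange resin, then cellulose, iPrOH/MeCN/aq NH4HCO3
Reagents that add atoms: tris(tetra-n-butylammonium) hydrogen diphosphate, CCCC[N+](CCCC)(CCCC)CCCC.CCCC[N+](CCCC)(CCCC)CCCC.CCCC[N+](CCCC)(CCCC)CCCC.OP([O-])(=O)OP([O-])([O-])=O
Why: SN2 displacement of the allylic bromide by the diphosphate anion in a dipolar aprotic solvent is the standard entry to allylic diphosphates and does not touch the olefin geometry.

Step 3
Reactants: 3 (2E,6E)-farnesyl diphosphate
Product: 8 8β-hydroxygermacra-1(10)E,4E,11(13)-trien-12-oic acid, via germacrene A 4 (not isolated), via germacratrien-12-ol 5 (not isolated), via germacratrien-12-al 6 (not isolated), via germacrene A acid 7 (not isolated)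
Conditions: germacrene A synthase, MgCl2; yeast microsomes with germacrene A oxidase, germacrene A acid 8β-hydroxylase (both CYP71 family) and NADPH-cytochrome P450 reductase; NADP+ (cat.), D-glucose, glucose dehydrogenase; air; HEPES pH 7.5, 30 °C; EtOAc extraction at pH 6, below 5 °C
Reagents that add atoms: dioxygen, O=O
Why: Terpene cyclisation followed by P450 C–H hydroxylations, each the native reaction of a sunflower-pathway enzyme: the synthase ionises the diphosphate, closes the C6–C7 ring bond (1,10-closure of the farnesyl chain) and loses a methyl proton, which fixes the C7 configuration and both E olefins in 4. The oxidase then takes C12 through 5 and 6 to the acid 7 in three turnovers and the second P450 hydroxylates C8 of 7 on the β face. Running the cascade in one pot keeps the volatile, Cope- and acid-labile hydrocarbon 4 at a low stationary concentration.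

Step 4
Reactants: 8 8β-hydroxygermacra-1(10)E,4E,11(13)-trien-12-oic acid
Product: 10 eupatolide (8β-hydroxygermacra-1(10)E,4E,11(13)-trien-12,6α-olide), via 6α-hydroxy acid 9 (not isolated)
Conditions: yeast microsomes with the sunflower-type germacrenoic acid 6α-hydroxylase (eupatolide synthase, CYP71 family) and NADPH-cytochrome P450 reductase; NADP+ (cat.), D-glucose, glucose dehydrogenase; air; potassium phosphate pH 7.5, 30 °C
Reagents that add atoms: dioxygen, O=O
Why: The heme-thiolate enzyme, reduced through its reductase, activates O2 to the oxoiron (formally tetravalent) porphyrin radical cation, which abstracts the α-hydrogen at C6 of carboxylate-bound 8; the allylic radical recombines with the iron-bound hydroxyl at C6 on the same face to give 9. This is C–H abstraction with oxygen rebound, the known reaction of costunolide-synthase-type P450 enzymes on germacrenoic acids; the member used here is the one whose native substrate carries the 8β-hydroxyl, since an enzyme tuned to the 8-deoxy acid cannot be assumed to accept 8. In 9 the 6α-hydroxyl adds to the C12 carboxyl carbon and water is lost without enzyme assistance, a 5-exo-trig closure (O–C6–C7–C11–C12, carbonyl oxygen exocyclic) that forms the O–C12 bond and the γ-lactone ring. The one new stereocentre, C6, is set by the enzyme through the face of abstraction and rebound, not by the ring closure: a 6β-alcohol would lactonise just as readily to the cis-fused isomer, so the trans fusion is a read-out of the α-face hydroxylation. The step needs regioselectivity for C6 over C2, C3, C9, C14 and C15 and chemoselectivity over epoxidation of the two trisubstituted olefins; both come from the binding of the C12 carboxylate and the 8β-hydroxyl, which places only C6–Hα above the iron. The 8β-hydroxyl is also 1,4 to C12 but, lying cis to the side chain, is not expected to lactonise at neutral pH, so no 8,12-olide should compete. Neutral buffer and 30 °C hold back proton-induced transannular cyclisation and Cope rearrangement of the diene.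

Step 5
Reactants: 10 eupatolide
Product: 11 3β-hydroxyeupatolide (3β,8β-dihydroxygermacra-1(10)E,4E,11(13)-trien-12,6α-olide)
Conditions: yeast microsomes with the feverfew-type germacranolide 3β-hydroxylase (CYP71 family) and NADPH-cytochrome P450 reductase; NADP+ (cat.), D-glucose, glucose dehydrogenase; air; potassium phosphate pH 7.5, 30 °C
Reagents that add atoms: dioxygen, O=O
Why: P450 allylic hydroxylation (hydrogen abstraction, oxygen rebound) at C3–Hβ, the known reaction of this enzyme on costunolide and parthenolide, of which 10 is the 8β-hydroxy analogue; the enzyme sets the 3β configuration and leaves the E geometry of C4=C5 untouched. SeO2/tBuOOH is avoided because on these ring olefins it is expected to oxidise the C15 or C14 methyl with inversion of the olefin geometry.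

Step 6
Reactants: 11 3β-hydroxyeupatolide
Product: 12 3β-(tert-butyldimethylsilyloxy)-8β-hydroxygermacra-1(10)E,4E,11(13)-trien-12,6α-olide
Conditions: TBSCl (1.1 equiv), imidazole, CH2Cl2/DMF, −20 to 0 °C
Reagents that add atoms: tert-butyldimethylsilyl chloride, CC(C)(C)[Si](C)(C)Cl
Why: Silylation is expected to favour the peripheral allylic 3β-hydroxyl, flanked by a CH2 and an sp2 carbon, over the 8β-hydroxyl next to the ring-fusion methine under the lactone. The silyl ether later differentiates the two secondary alcohols for acylation, shields the β face at C4 and switches off hydroxyl-directed epoxidation of C4=C5.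

Step 7
Reactants: 12 3-O-silyl ether of 3β-hydroxyeupatolide
Product: 13 1β,10α-epoxy-3β-(tert-butyldimethylsilyloxy)-8β-hydroxygermacra-4E,11(13)-dien-12,6α-olide
Conditions: mCPBA (1.05 equiv), NaHCO3, CH2Cl2, −20 to 0 °C
Reagents that add atoms: 3-chloroperoxybenzoic acid, OOC(=O)c1cccc(Cl)c1
Why: Prilezhaev epoxidation of the more nucleophilic C1=C10; C4=C5 is deactivated and screened by its allylic silyloxy and acyloxy neighbours and C11=C13 is conjugated. In the crown conformation of the (E,E)-diene the peracid reaches only the outer face of the olefin, which gives the 1β,10α-epoxide as in the 8-deoxy series. The bicarbonate buffer prevents acid-triggered transannular cyclisation of the epoxide onto C4=C5.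

Step 8
Reactants: 13 1β,10α-epoxide
Product: 14 13-(dimethylamino)-1β,10α-epoxy-3β-(tert-butyldimethylsilyloxy)-8β-hydroxy-11βH-germacr-4E-en-12,6α-olide
Conditions: Me2NH (2 M in THF), MeOH, 0 °C to rt
Reagents that add atoms: dimethylamine, CNC
Why: Aza-Michael addition to the exo-methylene lactone removes the only other C=C that would accept a hydrogen atom in step 9. Protonation of the enolate is expected to give the 11βH epimer, and this centre is destroyed again in step 12.

Step 9
Reactants: 14 amine adduct
Product: 15 13-(dimethylamino)-1β,10α-epoxy-3β-(tert-butyldimethylsilyloxy)-4α,8β-dihydroxy-11βH-germacran-12,6α-olide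
Conditions: Co(acac)2 (20 mol %), PhSiH3, O2 (1 atm), THF/iPrOH, rt
Reagents that add atoms: dioxygen, O=O
Why: Mukaiyama hydration: a cobalt hydride formed from Co(acac)2, PhSiH3 and O2 transfers a hydrogen atom to C5 of the only remaining olefin, the tertiary C4 radical captures O2 and the peroxide is reduced by the silane to the alcohol (Markovnikov regiochemistry). Oxygen is expected to arrive on the α face, anti to the bulky 3β-silyloxy group on the neighbouring carbon, which sets the 4α-hydroxy-4β-methyl centre. The epoxide is not adjacent to the radical and stays closed.

Step 10
Reactants: 15 4α-carbinol; 16 angelic acid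
Product: 18 8β-angeloyloxy-13-(dimethylamino)-1β,10α-epoxy-3β-(tert-butyldimethylsilyloxy)-4α-hydroxy-11βH-germacran-12,6α-olide, via mixed anhydride 17 (not isolated)
Conditions: 16, 2,4,6-Cl3C6H2COCl, Et3N, toluene, rt; then 15, toluene, 75 °C
Reagents that add atoms: none
Why: Yamaguchi esterification run without a nucleophilic catalyst: the 8β-hydroxyl attacks the less hindered angeloyl carbonyl of 17, and the absence of DMAP avoids the addition–elimination path that turns angelates into tiglates. The tertiary 4α-hydroxyl and the silylated C3 oxygen do not react, so only C8 is acylated.

Step 11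
Reactants: 18 silylated angelate
Product: 19 8β-angeloyloxy-13-(dimethylamino)-1β,10α-epoxy-3β,4α-dihydroxy-11βH-germacran-12,6α-olide
Conditions: nBu4NF, AcOH (1:1), THF, 0 °C to rt
Reagents that add atoms: none
Why: Fluoride-induced Si–O cleavage, buffered with acetic acid so that no alkoxide is free to open the epoxide transannularly or to attack the esters. The exo-methylene is still masked, so fluoride and acetate meet no Michael acceptor.

Step 12
Reactants: 19 amine adduct of the target
Product: 21 argophyllin A, via methiodide 20 (not isolated)
Conditions: MeI, THF, rt; then aq NaHCO3, rt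
Reagents that add atoms: none
Why: N-Methylation gives the quaternary ammonium salt 20, whose Hofmann-type β-elimination (E1cB through the lactone enolate) at bicarbonate pH restores the C11=C13 double bond. The C11 stereocentre disappears and no other centre is touched.

## Compound list

1 | (2E,6E)-farnesol | CC(C)=CCC/C(C)=C/CC/C(C)=C/CO | starting material
2 | (2E,6E)-farnesyl bromide | CC(C)=CCC/C(C)=C/CC/C(C)=C/CBr | intermediate
3 | (2E,6E)-farnesyl diphosphate (handled as its ammonium salt; free-acid SMILES) | CC(C)=CCC/C(C)=C/CC/C(C)=C/COP(=O)(O)OP(=O)(O)O | intermediate
4 | (+)-(R)-germacrene A (not isolated) | C=C(C)[C@H]1C/C=C(C)/CC/C=C(C)/CC1 | intermediate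
5 | germacra-1(10)E,4E,11(13)-trien-12-ol (not isolated) | C=C(CO)[C@H]1C/C=C(C)/CC/C=C(C)/CC1 | intermediate
6 | germacra-1(10)E,4E,11(13)-trien-12-al (not isolated) | C=C(C=O)[C@H]1C/C=C(C)/CC/C=C(C)/CC1 | intermediate
7 | germacrene A acid, germacra-1(10)E,4E,11(13)-trien-12-oic acid (not isolated) | C=C(C(=O)O)[C@H]1C/C=C(C)/CC/C=C(C)/CC1 | intermediate
8 | 8β-hydroxygermacra-1(10)E,4E,11(13)-trien-12-oic acid | C=C(C(=O)O)[C@H]1C/C=C(C)/CC/C=C(C)/C[C@H]1O | intermediate
9 | 6α,8β-dihydroxygermacra-1(10)E,4E,11(13)-trien-12-oic acid (not isolated) | C=C(C(=O)O)[C@H]1[C@H](O)/C=C(C)/CC/C=C(C)/C[C@H]1O | intermediate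
10 | eupatolide (8β-hydroxycostunolide) | C=C1C(=O)O[C@@H]2/C=C(C)/CC/C=C(C)/C[C@@H](O)[C@@H]12 | intermediate
11 | 3β-hydroxyeupatolide | C=C1C(=O)O[C@@H]2/C=C(C)/[C@@H](O)C/C=C(C)/C[C@@H](O)[C@@H]12 | intermediate
12 | 3-O-tert-butyldimethylsilyl ether of 11 | C=C1C(=O)O[C@@H]2/C=C(C)/[C@@H](O[Si](C)(C)C(C)(C)C)C/C=C(C)/C[C@@H](O)[C@@H]12 | intermediate
13 | 1β,10α-epoxide of 12 | C=C1C(=O)O[C@@H]2/C=C(C)/[C@@H](O[Si](C)(C)C(C)(C)C)C[C@H]3O[C@]3(C)C[C@@H](O)[C@@H]12 | intermediate
14 | 13-dimethylamino-11βH,13-dihydro adduct of 13 | CN(C)C[C@@H]1C(=O)O[C@@H]2/C=C(C)/[C@@H](O[Si](C)(C)C(C)(C)C)C[C@H]3O[C@]3(C)C[C@@H](O)[C@@H]12 | intermediate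
15 | 4α-hydroxy-4,5-dihydro derivative of 14 (4β-methyl, C5 methylene) | CN(C)C[C@@H]1C(=O)O[C@@H]2C[C@](C)(O)[C@@H](O[Si](C)(C)C(C)(C)C)C[C@H]3O[C@]3(C)C[C@@H](O)[C@@H]12 | intermediate
16 | angelic acid, (Z)-2-methylbut-2-enoic acid | C/C=C(/C)C(=O)O | starting material
17 | angelic 2,4,6-trichlorobenzoic anhydride (not isolated) | C/C=C(/C)C(=O)OC(=O)c1c(Cl)cc(Cl)cc1Cl | intermediate
18 | 8-O-angelate of 15 | CN(C)C[C@@H]1C(=O)O[C@@H]2C[C@](C)(O)[C@@H](O[Si](C)(C)C(C)(C)C)C[C@H]3O[C@]3(C)C[C@@H](OC(=O)/C(C)=C\C)[C@@H]12 | intermediate
19 | 13-dimethylamino-11βH,13-dihydroargophyllin A | CN(C)C[C@@H]1C(=O)O[C@@H]2C[C@](C)(O)[C@@H](O)C[C@H]3O[C@]3(C)C[C@@H](OC(=O)/C(C)=C\C)[C@@H]12 | intermediate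
20 | N-methyl quaternary ammonium iodide of 19 (not isolated) | C[N+](C)(C)C[C@@H]1C(=O)O[C@@H]2C[C@](C)(O)[C@@H](O)C[C@H]3O[C@]3(C)C[C@@H](OC(=O)/C(C)=C\C)[C@@H]12.[I-] | intermediate
21 | argophyllin A (8β-angeloyloxy-1β,10α-epoxy-3β,4α-dihydroxygermacr-11(13)-en-12,6α-olide) | C=C1C(=O)O[C@@H]2C[C@](C)(O)[C@@H](O)C[C@H]3O[C@]3(C)C[C@@H](OC(=O)/C(C)=C\C)[C@@H]12 | target

## Step count and least certain steps

Total step count: 12. Longest linear sequence: 12 steps (1 to 21); 16 enters in step 10.

Step 4 (key step). The most likely failure is slow, poorly coupled turnover of the membrane-bound P450 outside the cell, during which 8 is lost through proton-induced transannular cyclisation and Cope rearrangement of its diene on isolation, storage and incubation. Fallback: the isolation of 8 is given up and steps 3 and 4 are fused. The fallback sets out from 3, to which the synthase and microsomes carrying all three pathway P450 enzymes are applied together, so that 8 is hydroxylated at C6 as fast as it forms. It returns to the route at 10 and makes no new compound (F0).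

Step 5. The most likely failure is rejection of the substrate, or hydroxylation at another carbon, because the 8β-hydroxyl changes the binding mode in an enzyme shaped for 8-deoxy lactones. Fallback, by chemical oxidation once C4=C5 is the only ring olefin left: it sets out from 10, which buffered mCPBA would convert into 1β,10α-epoxyeupatolide F1. Radical allylic oxidation with Rh2(cap)4 and tBuOOH is then expected to attack C3, the only secondary allylic C–H (C6–H lies in the nodal plane of the olefin, C15 is primary), and to give 3-oxo-1β,10α-epoxyeupatolide F2. This ketone would be reduced at once (NaBH4, CeCl3·7H2O, MeOH, −78 °C; Luche reduction, hydride expected from the ring exterior) to 3β-hydroxy-1β,10α-epoxyeupatolide F3, because enolisation towards C2 would open the epoxide. Silylation of F3 (TBSCl, imidazole) returns to the route at 13.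

Step 9. The most likely failures are poor facial selectivity when O2 captures the planar C4 radical in a flexible ring, and sluggish hydrogen-atom transfer to an olefin flanked by two oxygenated carbons. Oxidation of the tertiary amine, which would unmask the lactone early, is a further risk. Fallback, which sets C4 on a conjugated ketone and postpones the epoxide: it sets out from 11.
- MnO2 would oxidise the allylic alcohol to 3-oxoeupatolide F4, and Me2NH would mask the lactone as the dimethylamine adduct F5.
- Reductive α-hydroxylation of the enone (Mn(dpm)3, PhSiH3, O2, iPrOH, 0 °C), in which conjugate hydrogen-atom transfer to C5 is expected to outrun hydration of the isolated C1=C10 olefin, would give the 4α-hydroxy-3-ketone F6.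
- Acylation of F6 with 17 as in step 10 would give the 8-angelate F7, and reduction of the ketone (NaBH4, CeCl3·7H2O, −78 °C) the 3β,4α-diol F8.
- MeI and then NaHCO3 would pass through the methiodide F9 to 1,10-deoxyargophyllin A F10.
- Buffered mCPBA, which now finds a single electron-rich olefin, would close the sequence at 21.

Step 10. The most likely failures are Z to E isomerisation of the angeloyl unit and incomplete acylation of the hindered hydroxyl at the temperature required; opening of the epoxide by the 4α-hydroxyl, promoted by the ammonium salts, is a further risk. Fallback, which builds the Z olefin on the substrate: it sets out from 15. Acylation with 2-(diphenoxyphosphoryl)propanoic acid (carbodiimide, catalytic DMAP, rt; no isomerisable olefin is present) would give the 2-(diphenoxyphosphoryl)propanoate F11 as a mixture of epimers at the phosphonate carbon. A Z-selective Ando olefination with acetaldehyde (DBU, NaI, THF, −78 to 0 °C) would then form the angelate and return to the route at 18.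

Step 3. The most likely failure is loss of flux: escape or rearrangement of volatile 4 before it is oxidised, and stalling at 5, 6 or 7 because four successive P450 turnovers depend on reductase coupling and cofactor recycling. Fallback: the cell-free cascade is replaced by fermentation. A yeast strain with an up-regulated mevalonate pathway makes 3 inside the cell from glucose, and the synthase, oxidase, reductase and 8β-hydroxylase expressed in the same cell convert it into 8, which is extracted from the buffered culture. The fallback sets out from cell-made 3 (steps 1 and 2 then fall away), returns at 8 and makes no new compound (F0).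

## Further compounds

F0 | step 4 | none | none
F1 | step 5 | 1β,10α-epoxyeupatolide | C=C1C(=O)O[C@@H]2/C=C(C)/CC[C@H]3O[C@]3(C)C[C@@H](O)[C@@H]12
F2 | step 5 | 3-oxo-1β,10α-epoxyeupatolide | C=C1C(=O)O[C@@H]2/C=C(C)/C(=O)C[C@H]3O[C@]3(C)C[C@@H](O)[C@@H]12
F3 | step 5 | 3β-hydroxy-1β,10α-epoxyeupatolide | C=C1C(=O)O[C@@H]2/C=C(C)/[C@@H](O)C[C@H]3O[C@]3(C)C[C@@H](O)[C@@H]12
F4 | step 9 | 3-oxoeupatolide | C=C1C(=O)O[C@@H]2/C=C(C)/C(=O)C/C=C(C)/C[C@@H](O)[C@@H]12
F5 | step 9 | 13-dimethylamino-11βH,13-dihydro-3-oxoeupatolide | CN(C)C[C@@H]1C(=O)O[C@@H]2/C=C(C)/C(=O)C/C=C(C)/C[C@@H](O)[C@@H]12
F6 | step 9 | 13-dimethylamino-4α,8β-dihydroxy-3-oxo-11βH-germacr-1(10)E-en-12,6α-olide | CN(C)C[C@@H]1C(=O)O[C@@H]2C[C@](C)(O)C(=O)C/C=C(C)/C[C@@H](O)[C@@H]12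
F7 | step 9 | 8-O-angelate of F6 | CN(C)C[C@@H]1C(=O)O[C@@H]2C[C@](C)(O)C(=O)C/C=C(C)/C[C@@H](OC(=O)/C(C)=C\C)[C@@H]12
F8 | step 9 | 8β-angeloyloxy-13-dimethylamino-3β,4α-dihydroxy-11βH-germacr-1(10)E-en-12,6α-olide | CN(C)C[C@@H]1C(=O)O[C@@H]2C[C@](C)(O)[C@@H](O)C/C=C(C)/C[C@@H](OC(=O)/C(C)=C\C)[C@@H]12
F9 | step 9 | N-methyl quaternary ammonium iodide of F8 | C[N+](C)(C)C[C@@H]1C(=O)O[C@@H]2C[C@](C)(O)[C@@H](O)C/C=C(C)/C[C@@H](OC(=O)/C(C)=C\C)[C@@H]12.[I-]
F10 | step 9 | 1,10-deoxyargophyllin A (8β-angeloyloxy-3β,4α-dihydroxygermacra-1(10)E,11(13)-dien-12,6α-olide) | C=C1C(=O)O[C@@H]2C[C@](C)(O)[C@@H](O)C/C=C(C)/C[C@@H](OC(=O)/C(C)=C\C)[C@@H]12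
F11 | step 10 | 8-O-[2-(diphenoxyphosphoryl)propanoate] of 15 | CN(C)C[C@@H]1C(=O)O[C@@H]2C[C@](C)(O)[C@@H](O[Si](C)(C)C(C)(C)C)C[C@H]3O[C@]3(C)C[C@@H](OC(=O)C(C)P(=O)(Oc4ccccc4)Oc5ccccc5)[C@@H]12
F0 | step 3 | none | none
A1 | alternative 1 | open-chain C6 aldoxime with the C1/C10 epoxide, 3-O-TBS, 8-O-TES, C12 methyl ester and isopropenyl terminus (C4=C5) | COC(=O)C[C@@H](/C=N/O)[C@H](O[Si](CC)(CC)CC)C[C@@]1(C)O[C@@H]1C[C@H](O[Si](C)(C)C(C)(C)C)C(C)=C
A2 | alternative 1 | ten-membered carbocycle bridged by the C6=N–O–C4 isoxazoline | COC(=O)C[C@H]1C2=NO[C@@](C)(C2)[C@@H](O[Si](C)(C)C(C)(C)C)C[C@H]3O[C@]3(C)C[C@H]1O[Si](CC)(CC)CC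
A3 | alternative 2 | trans-1-[(E)-2-(dimethylphenylsilyl)vinyl]-2-isopropenylcyclohexanol carrying the C3 and C4 MOM ethers | O[C@]1(/C=C/[Si](C)(C)c2ccccc2)C[C@](C)(OCOC)[C@@H](OCOC)C[C@@H]1C(C)=C
A4 | alternative 2 | 8-(dimethylphenylsilyl)-3,4-bis(methoxymethoxy)-(E)-cyclodec-1(10)-en-6-one | O=C1C[C@](C)(OCOC)[C@@H](OCOC)C/C=C(C)/C[C@@H]([Si](C)(C)c2ccccc2)C1
A5 | alternative 3 | cis-fused hydroazulene with C4 tertiary alcohol, C1 mesylate, C10 methyl and the C3, C6, C7, C8 substituents | C=C(COCc1ccc(OC)cc1)[C@H]2[C@H](OCc3ccc(OC)cc3)C[C@]4(O)[C@@H](O[Si](C(C)C)(C(C)C)C(C)C)C[C@@H](OS(C)(=O)=O)[C@]4(C)C[C@H]2O[Si](C)(C)C(C)(C)C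
A6 | alternative 3 | (E)-cyclodec-1(10)-en-4-one with 3-O-TIPS, 6-O-PMB, 8-O-TBS and the C7 side chain as its PMB ether | C=C(COCc1ccc(OC)cc1)[C@H]2[C@H](OCc3ccc(OC)cc3)CC(=O)[C@@H](O[Si](C(C)C)(C(C)C)C(C)C)C/C=C(C)/C[C@H]2O[Si](C)(C)C(C)(C)C
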